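**Retrosynthetic overview**
- Feature: ring A is locally symmetric about the line through C4a and C7. C6-OMe pairs with C8-OMe, and C5 (bearing OH) pairs with C8a (bearing O1). One symmetric ring A block with the same leaving group on C5 and C8a therefore serves both O1 and the 5-OH.
- End game: the benzyl ethers at O7 and O3' come off by hydrogenolysis. C5–OH is traced back to C5–Br by copper-catalysed hydroxylation next to the C4 carbonyl.
- Key disconnection: O1–C8a of ring C, opened to a 1-(2,6-dibromoaryl)-3-aryl-1,3-diketone. Enolate O-arylation at either bromide gives the same 5-bromoflavone.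
- Diketone: the C3–C4 bond is formed from the lithium enolate of O-benzylated 3-hydroxy-4-methoxyacetophenone and a 2,6-dibromobenzoyl chloride. The chloride comes from syringol by O-benzylation, double bromination, deprotonation of the last ring C–H and carboxylation.
- Ring order: rings A and B are bought as arenes. Ring C is the only ring made, in step 7.

Key step: step 7

Remark: the 1,3-diketone is drawn as the diketo tautomer although the chelated enol should dominate. The target is achiral, so no stereocentre has to be set.

**Step 1**
Reactants: 1 syringol (2,6-dimethoxyphenol); 2 benzyl bromide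
Product: 3 2-(benzyloxy)-1,3-dimethoxybenzene
Conditions: BnBr (1.1 equiv), K2CO3 (1.5 equiv), DMF, 60 °C
Reagents that add atoms: benzyl bromide (2), BrCc1ccccc1
Why: Williamson ether synthesis, in which the phenoxide, though flanked by two methoxy groups, is alkylated readily by the unhindered benzylic bromide, and the ether removes the phenol-directed para bromination that free syringol would undergo.

**Step 2**
Reactants: 3 2-(benzyloxy)-1,3-dimethoxybenzene
Product: 4 3-(benzyloxy)-1,5-dibromo-2,4-dimethoxybenzene
Conditions: NBS (2.1 equiv), MeCN, 0 °C → rt, dark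
Reagents that add atoms: N-bromosuccinimide, O=C1CCC(=O)N1Br
Why: Electrophilic aromatic bromination, in which the two outer methoxy groups stay in conjugation and direct to C4 and C6 of 3 while the crowded central benzyloxy group is twisted and leaves its para carbon least activated, as in the known 4,6-dibromination of 1,2,3-trialkoxybenzenes; the polar solvent and exclusion of light keep NBS away from the benzylic CH2.

**Step 3**
Reactants: 4 3-(benzyloxy)-1,5-dibromo-2,4-dimethoxybenzene; 5 carbon dioxide
Product: 7 4-(benzyloxy)-2,6-dibromo-3,5-dimethoxybenzoic acid, via aryllithium 6 (not isolated)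
Conditions: LDA (commercial solution, 1.1 equiv), THF, −78 °C; dry CO2 gas, −78 °C → rt; 1 M HCl
Reagents that add atoms: carbon dioxide (5), O=C=O
Why: Deprotonative lithiation and carboxylation, in which the only ring hydrogen is acidified by two ortho bromines and is removed by the amide base (an alkyllithium would exchange bromine instead), and the 2,6-dibromoaryllithium at −78 °C neither loses LiBr nor shifts halogen, because it is already the best-stabilised carbanion and no other ring C–H exists, so CO2 traps it as the carboxylate.

**Step 4**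
Reactants: 7 4-(benzyloxy)-2,6-dibromo-3,5-dimethoxybenzoic acid
Product: 8 4-(benzyloxy)-2,6-dibromo-3,5-dimethoxybenzoyl chloride
Conditions: (COCl)2 (1.5 equiv), DMF (cat.), CH2Cl2, 0 °C → rt; evaporate, use crude
Reagents that add atoms: oxalyl chloride, O=C(Cl)C(=O)Cl
Why: Acid chloride formation through the Vilsmeier-type chloroiminium salt, which activates even di-ortho-substituted benzoic acids under mild conditions that leave aryl bromides, methyl ethers and the benzyl ether untouched and give only volatile by-products.

**Step 5**
Reactants: 9 3-hydroxy-4-methoxyacetophenone; 2 benzyl bromide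
Product: 10 1-[3-(benzyloxy)-4-methoxyphenyl]ethan-1-one
Conditions: BnBr (1.1 equiv), K2CO3 (1.5 equiv), DMF, 60 °C
Reagents that add atoms: benzyl bromide (2), BrCc1ccccc1
Why: Williamson ether synthesis, in which carbonate deprotonates only the phenol and not the methyl ketone, so O-benzylation masks the acidic OH before enolate chemistry.

**Step 6**
Reactants: 10 1-[3-(benzyloxy)-4-methoxyphenyl]ethan-1-one; 8 4-(benzyloxy)-2,6-dibromo-3,5-dimethoxybenzoyl chloride
Product: 12 1-[4-(benzyloxy)-2,6-dibromo-3,5-dimethoxyphenyl]-3-[3-(benzyloxy)-4-methoxyphenyl]propane-1,3-dione, via lithium enolate 11 (not isolated)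
Conditions: LiHMDS (2.1 equiv), THF, −78 °C; then 8 in THF, −78 → 0 °C; 1 M HCl
Reagents that add atoms: none
Why: Claisen-type C-acylation of a ketone lithium enolate with an aroyl chloride, in which the tightly bound lithium enolate in THF at low temperature reacts at carbon and the second equivalent of base deprotonates the more acidic 1,3-diketone as it forms, shielding it from a second acylation.

**Step 7**
Reactants: 12 1-[4-(benzyloxy)-2,6-dibromo-3,5-dimethoxyphenyl]-3-[3-(benzyloxy)-4-methoxyphenyl]propane-1,3-dione
Product: 14 7-(benzyloxy)-2-[3-(benzyloxy)-4-methoxyphenyl]-5-bromo-6,8-dimethoxy-4H-chromen-4-one, via potassium enolate 13 (not isolated)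
Conditions: CuI (10 mol %), K2CO3 (2 equiv), dry DMF, 100 °C, Ar
Reagents that add atoms: none
Why: K2CO3 turns 12 into its chelating potassium enolate 13, and the enolate oxygen on the ring B side binds monovalent copper and so holds the metal beside one of the two ortho C–Br bonds of ring A. Oxidative addition into that bond followed by C–O reductive elimination from the trivalent copper intermediate makes O1–C8a; the closest known reaction type is the intramolecular Ullmann-type O-arylation of 1-(2-haloaryl)-1,3-diketones, an established flavone synthesis. Ring C closes as a six-membered ring by attack of oxygen on an aromatic carbon with bromide leaving outside the new ring (formally 6-exo), whereas arylation at the central carbon would have to build a four-membered benzocyclobutenone and is out of reach. No stereocentre is created. The step needs O-selectivity, which ring size secures, and a single substitution, which the substrate secures twice over: the two bromides are exchanged by the mirror plane through C1 and C4 of the aryl group, so closure at either gives the same 14, and after closure the enolate is consumed, so the bromide now at C5 has no internal nucleophile left. Copper is used rather than base alone because three alkoxy groups enrich the ring and the di-ortho-substituted aryl ketone is twisted out of conjugation, which weakens activation for a plain addition–elimination.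

**Step 8**
Reactants: 14 7-(benzyloxy)-2-[3-(benzyloxy)-4-methoxyphenyl]-5-bromo-6,8-dimethoxy-4H-chromen-4-one
Product: 15 7-(benzyloxy)-2-[3-(benzyloxy)-4-methoxyphenyl]-5-hydroxy-6,8-dimethoxy-4H-chromen-4-one
Conditions: Cu(acac)2 (5 mol %), N,N'-bis(4-hydroxy-2,6-dimethylphenyl)oxalamide (5 mol %), LiOH·H2O (3 equiv), DMSO/H2O, 80 °C, Ar; 1 M HCl
Reagents that add atoms: lithium hydroxide, [Li+].[OH-]
Why: Copper-catalysed hydroxylation of an aryl bromide (Ullmann-type C–O coupling with hydroxide), favoured here because the C5 bromide is ortho to the electron-withdrawing C4 carbonyl whose oxygen can hold copper next to the C–Br bond, while the oxalamide ligand allows a temperature at which the methyl and benzyl ethers are inert.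

**Step 9**
Reactants: 15 7-(benzyloxy)-2-[3-(benzyloxy)-4-methoxyphenyl]-5-hydroxy-6,8-dimethoxy-4H-chromen-4-one
Product: 16 acerosin (5,7-dihydroxy-2-(3-hydroxy-4-methoxyphenyl)-6,8-dimethoxy-4H-chromen-4-one)
Conditions: H2 (1 atm), 10% Pd/C, EtOAc/MeOH, rt
Reagents that add atoms: none
Why: Catalytic hydrogenolysis of aryl benzyl ethers, which cleaves both O–CH2Ph bonds at room temperature and one atmosphere while the conjugated C2–C3 double bond and the C4 carbonyl of a flavone are normally retained, and which is placed after step 8 because a C–Br bond would be reduced as well.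

**Compound list**
1 | syringol (2,6-dimethoxyphenol) | COc1cccc(OC)c1O | starting material
2 | benzyl bromide | BrCc1ccccc1 | starting material
3 | 2-(benzyloxy)-1,3-dimethoxybenzene | COc1cccc(OC)c1OCc1ccccc1 | intermediate
4 | 3-(benzyloxy)-1,5-dibromo-2,4-dimethoxybenzene | COc1c(Br)cc(Br)c(OC)c1OCc1ccccc1 | intermediate
5 | carbon dioxide | O=C=O | starting material
6 | [4-(benzyloxy)-2,6-dibromo-3,5-dimethoxyphenyl]lithium | [Li]c1c(Br)c(OC)c(OCc2ccccc2)c(OC)c1Br | intermediate (not isolated)
7 | 4-(benzyloxy)-2,6-dibromo-3,5-dimethoxybenzoic acid | OC(=O)c1c(Br)c(OC)c(OCc2ccccc2)c(OC)c1Br | intermediate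
8 | 4-(benzyloxy)-2,6-dibromo-3,5-dimethoxybenzoyl chloride | ClC(=O)c1c(Br)c(OC)c(OCc2ccccc2)c(OC)c1Br | intermediate
9 | 3-hydroxy-4-methoxyacetophenone | CC(=O)c1ccc(OC)c(O)c1 | starting material
10 | 1-[3-(benzyloxy)-4-methoxyphenyl]ethan-1-one | CC(=O)c1ccc(OC)c(OCc2ccccc2)c1 | intermediate
11 | lithium 1-[3-(benzyloxy)-4-methoxyphenyl]ethen-1-olate | [Li+].[O-]C(=C)c1ccc(OC)c(OCc2ccccc2)c1 | intermediate (not isolated)
12 | 1-[4-(benzyloxy)-2,6-dibromo-3,5-dimethoxyphenyl]-3-[3-(benzyloxy)-4-methoxyphenyl]propane-1,3-dione | O=C(CC(=O)c1ccc(OC)c(OCc2ccccc2)c1)c1c(Br)c(OC)c(OCc2ccccc2)c(OC)c1Br | intermediate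
13 | potassium (Z)-3-[4-(benzyloxy)-2,6-dibromo-3,5-dimethoxyphenyl]-1-[3-(benzyloxy)-4-methoxyphenyl]-3-oxoprop-1-en-1-olate | [K+].[O-]/C(=C\C(=O)c1c(Br)c(OC)c(OCc2ccccc2)c(OC)c1Br)c1ccc(OC)c(OCc2ccccc2)c1 | intermediate (not isolated)
14 | 7-(benzyloxy)-2-[3-(benzyloxy)-4-methoxyphenyl]-5-bromo-6,8-dimethoxy-4H-chromen-4-one | COc1ccc(-c2cc(=O)c3c(Br)c(OC)c(OCc4ccccc4)c(OC)c3o2)cc1OCc1ccccc1 | intermediate
15 | 7-(benzyloxy)-2-[3-(benzyloxy)-4-methoxyphenyl]-5-hydroxy-6,8-dimethoxy-4H-chromen-4-one | COc1ccc(-c2cc(=O)c3c(O)c(OC)c(OCc4ccccc4)c(OC)c3o2)cc1OCc1ccccc1 | intermediate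
16 | acerosin | COc1ccc(-c2cc(=O)c3c(O)c(OC)c(O)c(OC)c3o2)cc1O | target

**Step count**
- Total step count: 9.
- Longest linear sequence: 8 steps (1, 2, 3, 4, 6, 7, 8, 9). Step 5 is the side branch.

**Steps most likely to fail**

Step 7.
- What may go wrong: copper insertion may be slow, because the C–Br bond sits on an electron-rich ring between a methoxy group and a twisted acyl group. At the temperature then needed, three processes may overtake ring closure: retro-Claisen cleavage of the diketone by traces of water, reductive loss of bromine, or later substitution of the surviving bromide.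
- Fallback: it sets out from 4 and 10 and comes back at 14. Ring C is built by carbonylative annulation, so O1–C8a no longer has to be made by copper.
- Ring A part: one of the two equivalent bromides of 4 undergoes bromine–lithium exchange with n-BuLi (1 equiv) in the presence of B(OiPr)3 at −78 °C. Aqueous work-up should give [3-(benzyloxy)-5-bromo-2,4-dimethoxyphenyl]boronic acid F1. H2O2/NaOH should oxidise it to 3-(benzyloxy)-5-bromo-2,4-dimethoxyphenol F2. NIS in MeCN should iodinate the only free ring position, ortho to the hydroxyl, to give 3-(benzyloxy)-5-bromo-6-iodo-2,4-dimethoxyphenol F3.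
- Ring B part: enolate 11, made from 10, is trapped with ClP(O)(OEt)2 as 1-[3-(benzyloxy)-4-methoxyphenyl]ethenyl diethyl phosphate F4. Excess LDA eliminates phosphate from it to give 2-(benzyloxy)-4-ethynyl-1-methoxybenzene F5.
- Union: carbonylative Sonogashira coupling of F3 with F5 (PdCl2(PPh3)2, CO 1 atm, Et2NH) should engage C–I before C–Br. It should give 1-[4-(benzyloxy)-2-bromo-6-hydroxy-3,5-dimethoxyphenyl]-3-[3-(benzyloxy)-4-methoxyphenyl]prop-2-yn-1-one F6 in the flask. The secondary amine then closes F6 in the 6-endo mode to 14.

Step 8.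
- What may go wrong: hydroxide may attack C2, open ring C and trigger retro-Claisen fragmentation. The coupling at the di-ortho-substituted bromide may also be sluggish, or the C–Br bond may be reduced.
- What is harmless: mere opening and reclosure of ring C does no damage. C5 and C8a are mirror-related, so reclosure through either oxygen leads to the same flavone and no Wessely–Moser isomer can arise.
- Fallback: it sets out from 14 and comes back at the target 16. Hydroxide is replaced by methoxide, whose copper-mediated coupling with bromoflavones is established.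
- First stage: NaOMe and CuBr in DMF/MeOH at about 110 °C should give 7-(benzyloxy)-2-[3-(benzyloxy)-4-methoxyphenyl]-5,6,8-trimethoxy-4H-chromen-4-one F7.
- Second stage: BCl3 with pentamethylbenzene in CH2Cl2 (−78 → 0 °C) should remove both benzyl groups. Through the boron chelate with the C4 carbonyl it should also cleave only the 5-O-methyl group, giving 16 directly.

Step 6.
- What may go wrong: the enolate may be acylated at oxygen, attack on the di-ortho-substituted acid chloride may be slow, or the acid chloride may be consumed by the excess amide base.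
- Fallback: it sets out from 4 (through 6) and 10 (through 11) and comes back at 12. Acylation is replaced by aldol addition and oxidation.
- First stage: aryllithium 6 is quenched with DMF to give 4-(benzyloxy)-2,6-dibromo-3,5-dimethoxybenzaldehyde F8.
- Second stage: enolate 11 adds to this much less demanding electrophile at −78 °C. The product should be racemic 3-[4-(benzyloxy)-2,6-dibromo-3,5-dimethoxyphenyl]-1-[3-(benzyloxy)-4-methoxyphenyl]-3-hydroxypropan-1-one F9.
- Third stage: Dess–Martin periodinane in CH2Cl2 should oxidise the carbinol to diketone 12, which erases the stereocentre.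

**Further compounds**
F1 | step 7 | [3-(benzyloxy)-5-bromo-2,4-dimethoxyphenyl]boronic acid | COc1c(B(O)O)cc(Br)c(OC)c1OCc1ccccc1
F2 | step 7 | 3-(benzyloxy)-5-bromo-2,4-dimethoxyphenol | COc1c(O)cc(Br)c(OC)c1OCc1ccccc1
F3 | step 7 | 3-(benzyloxy)-5-bromo-6-iodo-2,4-dimethoxyphenol | COc1c(O)c(I)c(Br)c(OC)c1OCc1ccccc1
F4 | step 7 | 1-[3-(benzyloxy)-4-methoxyphenyl]ethenyl diethyl phosphate | C=C(OP(=O)(OCC)OCC)c1ccc(OC)c(OCc2ccccc2)c1
F5 | step 7 | 2-(benzyloxy)-4-ethynyl-1-methoxybenzene | C#Cc1ccc(OC)c(OCc2ccccc2)c1
F6 | step 7 | 1-[4-(benzyloxy)-2-bromo-6-hydroxy-3,5-dimethoxyphenyl]-3-[3-(benzyloxy)-4-methoxyphenyl]prop-2-yn-1-one | O=C(C#Cc1ccc(OC)c(OCc2ccccc2)c1)c1c(O)c(OC)c(OCc2ccccc2)c(OC)c1Br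
F7 | step 8 | 7-(benzyloxy)-2-[3-(benzyloxy)-4-methoxyphenyl]-5,6,8-trimethoxy-4H-chromen-4-one | COc1ccc(-c2cc(=O)c3c(OC)c(OC)c(OCc4ccccc4)c(OC)c3o2)cc1OCc1ccccc1
F8 | step 6 | 4-(benzyloxy)-2,6-dibromo-3,5-dimethoxybenzaldehyde | O=Cc1c(Br)c(OC)c(OCc2ccccc2)c(OC)c1Br
F9 | step 6 | 3-[4-(benzyloxy)-2,6-dibromo-3,5-dimethoxyphenyl]-1-[3-(benzyloxy)-4-methoxyphenyl]-3-hydroxypropan-1-one (racemic) | O=C(CC(O)c1c(Br)c(OC)c(OCc2ccccc2)c(OC)c1Br)c1ccc(OC)c(OCc2ccccc2)c1
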